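When does this flask hold most target: at the early peak of the blue run, or later, in a slow rise towards the longest time allowed?

all flasks: substrate 20 mM
- blue: reagent 0.60 equiv; the very flask that is asked about, followed so far
- flask: reagent 0.600 equiv; time 6.0 h

blue run (percent of the substrate charged)

| time / min | target / % | substrate / % |
|---|---|---|
| 2.00 | 3.9 | 90.2 |
| 5.00 | 9.0 | 61.6 |
| 10.0 | 10.6 | 25.8 |
| 20.0 | 8.5 | 7.2 |
| 50.0 | 7.1 | 0.4 |
| 120 | 7.5 | 0 |

(standard deviation of a reading: 0.3 percentage points)

- the numbers in the tables scatter with a standard deviation of 0.3 percentage points

* when, up to 6.0 h, the flask holds most target
* the amount of target, in percent of the substrate charged, at that time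
* earliest time at which at least nineteen twentieths of that best amount are there
* latest time at which they still are

1. Turned round, the question asks what the blue run, which is this same flask followed so far, has to show for the best to lie late.
2. Take each target to come from one substrate. At 50.0 min the blue run then has a ceiling of 7.50 %: the ceiling is c target plus c substrate at one moment, the highest target that a later moment can reach if target has no other source.
3. A best after 50.0 min needs that ceiling above the highest reading, 10.6 % at 10.0 min. It stands lower, by 3.1 points against a scatter of 0.3 points.
4. So this reckoning puts the best before 50.0 min, near the 10.0 min reading.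
5. The forecast gives 10.9 % at 0.17 h, with the window from 0.125 h to 0.22 h. On a late rise it says “A slow late rise can't be fully excluded, but it is unlikely to pass 10.6% by 6 h”.
6. The flask gives 10.8 % at 0.135 h, with the window from 0.102 h to 0.188 h. The peak comes earlier than forecast.

    substrate + reagent + released group → target + 2 released group (k = 37.9 M⁻² s⁻¹)
    substrate + reagent → target + released group (k = 0.0311 M⁻¹ s⁻¹)
    substrate + target → side product (k = 0.656 M⁻¹ s⁻¹)

The best of 10.8 % lies above the ceiling of 7.50 % from the blue run. At 0.600 h the flask's ceiling is 8.70 %, also below that best. The neighbour flask with 34 mM of substrate keeps the equivalents of the recipe. At 6.00 h its substrate, the first charge to run out (the limiting reagent there), stands at 0 %, with 7.7 % of its reagent left. Its ceiling is then 10.8 %, below its best of 15.8 %.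

The earlier runs and the new flask are simulated on assumed constants, and the scatter is random.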